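**Retrosynthetic overview**

1. Labels used below: C1 (quaternary C–CH3), C2/C3 (CH2), C4 (C(OH)i-Pr), C5 (ring-fusion CH), C6 (CH–O-aroyl), C7, C8(CH3)=C9, C10 (CH–O-tigloyl).
2. Target ⇒ acylation of the bicyclic triol (C10 tiglate first, then C6 4-hydroxybenzoate). The seven-membered ring is closed last by ring-closing metathesis (C8=C9) between a C1 (1-hydroxyallyl) arm and a C5 (1-hydroxy-3-methylbut-3-enyl) arm held cis on the cyclopentane.
3. C10 carbinol ⇒ Ru-catalysed asymmetric transfer hydrogenation of an ynone, made by alkynyl opening of a bridged C10/O4 lactone; the lactone ⇒ C1 methylation of a cyclopentanecarboxylate enolate anti to the C5 arm.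
4. C6 ⇒ chelation-controlled methallylation of a β-hydroxy aldehyde; C4 ⇒ isopropylcerium addition to a 2-vinylcyclopentanone anti to the vinyl group.
5. The five-membered ring is present from the start: C5 ⇒ anti conjugate addition of a vinyl cuprate to the silyl ether of methyl (3R)-3-hydroxycyclopent-1-ene-1-carboxylate, made by ketoreductase reduction of the achiral keto ester 1.

Assumption: the SMILES is taken literally, i.e. a cis-fused hydroazulene (8a-CH3 and H-3a on the same face), (3R,3aS,4S,8S,8aR); simple commercial reagents are given under "Reagents that add atoms" and are not numbered.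

**Route**

Step 1
Reactants: 1 methyl 3-oxocyclopent-1-ene-1-carboxylate
Product: 2 methyl (3R)-3-hydroxycyclopent-1-ene-1-carboxylate
Conditions: ketoreductase (R-selective KRED), NADP+ (cat.), i-PrOH (10 vol %), potassium phosphate buffer pH 7.0, 30 °C
Reagents that add atoms: none
Why: A ketoreductase (NADPH-dependent alcohol dehydrogenase, oxidoreductase class) reduces only the C=O of the achiral enone and delivers hydride to one enantiotopic face, so this enzymatic asymmetric carbonyl reduction sets the first stereocentre (C4, R), from which all others are relayed.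

Step 2
Reactants: 2 methyl (3R)-3-hydroxycyclopent-1-ene-1-carboxylate
Product: 3 methyl (3R)-3-{[tert-butyl(dimethyl)silyl]oxy}cyclopent-1-ene-1-carboxylate
Conditions: t-BuMe2SiCl, imidazole, DMF, 0 → 23 °C
Reagents that add atoms: tert-butyl(chloro)dimethylsilane, CC(C)(C)[Si](C)(C)Cl
Why: Standard silyl ether protection of the allylic alcohol gives a bulky, non-leaving γ-substituent that will direct the next step; no stereocentre is touched.

Step 3
Reactants: 3 methyl (3R)-3-{[tert-butyl(dimethyl)silyl]oxy}cyclopent-1-ene-1-carboxylate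
Product: 5 methyl (1S,2R,3R)-3-{[tert-butyl(dimethyl)silyl]oxy}-2-ethenylcyclopentane-1-carboxylate, via silyl ketene acetal 4 (not isolated)
Conditions: CH2=CHMgBr (1.3 equiv), CuBr·SMe2 (10 mol %), Me3SiCl (1.2 equiv), THF, −78 → −30 °C; then NaOMe (cat.), MeOH, 0 → 23 °C
Reagents that add atoms: vinylmagnesium bromide, C=C[Mg]Br
Why: Copper-catalysed, Me3SiCl-accelerated conjugate addition puts the vinyl group on the β-carbon anti to the neighbouring silyloxy group (sets C5); methanolysis of the ketene acetal with methoxide equilibration gives the all-trans ester (C1–H is only a placeholder, re-set in step 10).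

Step 4
Reactants: 5 methyl (1S,2R,3R)-3-{[tert-butyl(dimethyl)silyl]oxy}-2-ethenylcyclopentane-1-carboxylate
Product: 6 methyl (1S,2R,3R)-2-ethenyl-3-hydroxycyclopentane-1-carboxylate
Conditions: HF·pyridine, THF, 0 → 23 °C
Reagents that add atoms: none
Why: Fluoride-driven desilylation frees the secondary alcohol under non-basic conditions that leave the ester and its α-stereocentre alone.

Step 5
Reactants: 6 methyl (1S,2R,3R)-2-ethenyl-3-hydroxycyclopentane-1-carboxylate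
Product: 7 methyl (1S,2R)-2-ethenyl-3-oxocyclopentane-1-carboxylate
Conditions: n-Pr4N[RuO4] (5 mol %), N-methylmorpholine N-oxide, 4 Å molecular sieves, CH2Cl2, 23 °C
Reagents that add atoms: none
Why: Neutral Ley–Griffith oxidation gives the β,γ-unsaturated ketone without moving the alkene into conjugation; the C4 carbinol centre is deliberately erased now that it has relayed its chirality to C5 (held in place by the trans ester at C1).

Step 6
Reactants: 7 methyl (1S,2R)-2-ethenyl-3-oxocyclopentane-1-carboxylate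
Product: 8 methyl (1S,2R,3R)-2-ethenyl-3-hydroxy-3-(propan-2-yl)cyclopentane-1-carboxylate
Conditions: i-PrMgCl, CeCl3, THF, −78 °C
Reagents that add atoms: isopropylmagnesium chloride, CC(C)[Mg]Cl
Why: The weakly basic organocerium reagent (Imamoto 1,2-addition) adds to the enolisable ketone in preference to the ester and attacks anti to the adjacent vinyl group, giving i-Pr cis to H-5 and the tertiary OH cis to the C5 arm (sets C4).

Step 7
Reactants: 8 methyl (1S,2R,3R)-2-ethenyl-3-hydroxy-3-(propan-2-yl)cyclopentane-1-carboxylate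
Product: 10 methyl (1S,2R,3R)-2-formyl-3-hydroxy-3-(propan-2-yl)cyclopentane-1-carboxylate, via ozonide 9 (not isolated)
Conditions: O3, CH2Cl2, −78 °C; then Me2S, −78 → 23 °C
Reagents that add atoms: ozone, [O-][O+]=O
Why: Ozonolysis with reductive work-up cuts the only alkene to the C6 aldehyde under neutral conditions, so the tertiary β-hydroxy aldehyde neither dehydrates nor epimerises.

Step 8
Reactants: 10 methyl (1S,2R,3R)-2-formyl-3-hydroxy-3-(propan-2-yl)cyclopentane-1-carboxylate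
Product: 11 methyl (1S,2S,3R)-3-hydroxy-2-[(1S)-1-hydroxy-3-methylbut-3-en-1-yl]-3-(propan-2-yl)cyclopentane-1-carboxylate
Conditions: 3-bromo-2-methylprop-1-ene, In powder, THF/H2O (1:1), 23 °C
Reagents that add atoms: 3-bromo-2-methylprop-1-ene, C=C(C)CBr
Why: In this indium-mediated Barbier allylation the metal bridges the free C4 hydroxyl and the aldehyde oxygen (Cram-chelate model), and the methallyl group attacks the open exo face of that ring-fused chelate, giving the (S)-carbinol at C6; the ester is not attacked.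

Step 9
Reactants: 11 methyl (1S,2S,3R)-3-hydroxy-2-[(1S)-1-hydroxy-3-methylbut-3-en-1-yl]-3-(propan-2-yl)cyclopentane-1-carboxylate
Product: 12 methyl (1S,2S,3R)-2-[(1S)-1-{[tert-butyl(dimethyl)silyl]oxy}-3-methylbut-3-en-1-yl]-3-hydroxy-3-(propan-2-yl)cyclopentane-1-carboxylate
Conditions: t-BuMe2SiOTf (1.1 equiv), 2,6-lutidine, CH2Cl2, −78 °C
Reagents that add atoms: tert-butyldimethylsilyl trifluoromethanesulfonate, CC(C)(C)[Si](C)(C)OS(=O)(=O)C(F)(F)F
Why: At low temperature the silyl triflate silylates the secondary hydroxyl much faster than the hindered tertiary one, which keeps the two oxygens distinguishable to the end.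

Step 10
Reactants: 12 methyl (1S,2S,3R)-2-[(1S)-1-{[tert-butyl(dimethyl)silyl]oxy}-3-methylbut-3-en-1-yl]-3-hydroxy-3-(propan-2-yl)cyclopentane-1-carboxylate
Product: 14 (1R,4R,7S)-7-[(1S)-1-{[tert-butyl(dimethyl)silyl]oxy}-3-methylbut-3-en-1-yl]-4-methyl-1-(propan-2-yl)-2-oxabicyclo[2.2.1]heptan-3-one, via methylated hydroxy ester 13 (not isolated)
Conditions: LiN(i-Pr)2 (2.3 equiv), THF, −78 °C; MeI, −78 → 0 °C; then 40 °C
Reagents that add atoms: iodomethane, CI
Why: Alkylation of the exocyclic ester enolate (alkoxide/enolate dianion) occurs anti to the bulky C5 side chain, creating the quaternary C1 with CH3 cis to H-5; only this epimer has the ester cis to the C4 alkoxide and lactonises to the bridged lactone, which isolates the correct isomer.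

Step 11
Reactants: 14 (1R,4R,7S)-7-[(1S)-1-{[tert-butyl(dimethyl)silyl]oxy}-3-methylbut-3-en-1-yl]-4-methyl-1-(propan-2-yl)-2-oxabicyclo[2.2.1]heptan-3-one
Product: 15 1-[(1R,2S,3R)-2-[(1S)-1-{[tert-butyl(dimethyl)silyl]oxy}-3-methylbut-3-en-1-yl]-3-hydroxy-1-methyl-3-(propan-2-yl)cyclopentyl]-3-(trimethylsilyl)prop-2-yn-1-one
Conditions: LiC≡CSiMe3 (1.3 equiv), THF, −78 → −40 °C; H2O
Reagents that add atoms: lithium (trimethylsilyl)acetylide, [Li]C#C[Si](C)(C)C
Why: Nucleophilic acyl substitution by the small, linear alkynyllithium gives a tetrahedral lithium hemiketalate that survives at low temperature and collapses to the ynone only on work-up, so a second addition is avoided; no stereocentre changes.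

Step 12
Reactants: 15 1-[(1R,2S,3R)-2-[(1S)-1-{[tert-butyl(dimethyl)silyl]oxy}-3-methylbut-3-en-1-yl]-3-hydroxy-1-methyl-3-(propan-2-yl)cyclopentyl]-3-(trimethylsilyl)prop-2-yn-1-one
Product: 16 (1R,2S,3R)-2-[(1S)-1-{[tert-butyl(dimethyl)silyl]oxy}-3-methylbut-3-en-1-yl]-3-[(1R)-1-hydroxy-3-(trimethylsilyl)prop-2-yn-1-yl]-3-methyl-1-(propan-2-yl)cyclopentan-1-ol
Conditions: Ru[(R,R)-TsDPEN](p-cymene) (2 mol %), i-PrOH, 23 °C
Reagents that add atoms: none
Why: Noyori asymmetric transfer hydrogenation of the ynone is catalyst-controlled (the alkyne takes the π-site, the quaternary carbon the alkyl site), so the (R,R)-catalyst sets C10 with its oxygen anti to the C1 methyl; isolated alkenes and the silyl groups are untouched.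

Step 13
Reactants: 16 (1R,2S,3R)-2-[(1S)-1-{[tert-butyl(dimethyl)silyl]oxy}-3-methylbut-3-en-1-yl]-3-[(1R)-1-hydroxy-3-(trimethylsilyl)prop-2-yn-1-yl]-3-methyl-1-(propan-2-yl)cyclopentan-1-ol
Product: 17 (1R,2S,3R)-2-[(1S)-1-{[tert-butyl(dimethyl)silyl]oxy}-3-methylbut-3-en-1-yl]-3-[(1S)-1-hydroxyprop-2-yn-1-yl]-3-methyl-1-(propan-2-yl)cyclopentan-1-ol
Conditions: K2CO3 (0.3 equiv), MeOH, 23 °C
Reagents that add atoms: none
Why: Base-catalysed methanolysis cleaves only the C(sp)–Si bond; the silyl ether on oxygen is stable, and the descriptor at C10 changes only because the priorities change.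

Step 14
Reactants: 17 (1R,2S,3R)-2-[(1S)-1-{[tert-butyl(dimethyl)silyl]oxy}-3-methylbut-3-en-1-yl]-3-[(1S)-1-hydroxyprop-2-yn-1-yl]-3-methyl-1-(propan-2-yl)cyclopentan-1-ol
Product: 18 (1R,2S,3R)-2-[(1S)-1-{[tert-butyl(dimethyl)silyl]oxy}-3-methylbut-3-en-1-yl]-3-[(1S)-1-hydroxyprop-2-en-1-yl]-3-methyl-1-(propan-2-yl)cyclopentan-1-ol
Conditions: H2 (1 atm), Pd/CaCO3 poisoned with Pb(OAc)2 (Lindlar catalyst), quinoline, EtOAc, 23 °C
Reagents that add atoms: none
Why: Lindlar semi-hydrogenation stops at the alkene and does not touch the 1,1-disubstituted olefin, giving the vinyl carbinol needed for metathesis.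

Step 15
Reactants: 18 (1R,2S,3R)-2-[(1S)-1-{[tert-butyl(dimethyl)silyl]oxy}-3-methylbut-3-en-1-yl]-3-[(1S)-1-hydroxyprop-2-en-1-yl]-3-methyl-1-(propan-2-yl)cyclopentan-1-ol
Product: 19 (3R,3aS,4S,8S,8aR)-4-{[tert-butyl(dimethyl)silyl]oxy}-6,8a-dimethyl-3-(propan-2-yl)-1,2,3,3a,4,5,8,8a-octahydroazulene-3,8-diol
Conditions: second-generation Grubbs catalyst (H2IMes)(PCy3)Cl2Ru=CHPh (5 mol %), CH2Cl2 (3 mM), 40 °C
Reagents that add atoms: none
Why: Ring-closing metathesis starts at the vinyl carbinol and closes onto the 1,1-disubstituted olefin; because the two arms are cis on the cyclopentane, the cis-fused seven-membered ring with the trisubstituted C8=C9 bond forms with loss of ethene.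

Step 16
Reactants: 19 (3R,3aS,4S,8S,8aR)-4-{[tert-butyl(dimethyl)silyl]oxy}-6,8a-dimethyl-3-(propan-2-yl)-1,2,3,3a,4,5,8,8a-octahydroazulene-3,8-diol
Product: 20 (3R,3aS,4S,8S,8aR)-4-{[tert-butyl(dimethyl)silyl]oxy}-3-hydroxy-6,8a-dimethyl-3-(propan-2-yl)-1,2,3,3a,4,5,8,8a-octahydroazulen-8-yl (2E)-2-methylbut-2-enoate
Conditions: (2E)-2-methylbut-2-enoic anhydride, DMAP, Et3N, CH2Cl2, 23 → 40 °C
Reagents that add atoms: (2E)-2-methylbut-2-enoic anhydride, C/C=C(\C)C(=O)OC(=O)/C(C)=C/C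
Why: DMAP-catalysed acylation esterifies the secondary allylic C10 hydroxyl while the tertiary C4 hydroxyl stays free; the anhydride (not the acid chloride) avoids vinylketene deconjugation, and the E (tigloyl) geometry is the stable one.

Step 17
Reactants: 20 (3R,3aS,4S,8S,8aR)-4-{[tert-butyl(dimethyl)silyl]oxy}-3-hydroxy-6,8a-dimethyl-3-(propan-2-yl)-1,2,3,3a,4,5,8,8a-octahydroazulen-8-yl (2E)-2-methylbut-2-enoate
Product: 21 (3R,3aS,4S,8S,8aR)-3,4-dihydroxy-6,8a-dimethyl-3-(propan-2-yl)-1,2,3,3a,4,5,8,8a-octahydroazulen-8-yl (2E)-2-methylbut-2-enoate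
Conditions: HF·pyridine, pyridine/THF, 0 → 23 °C
Reagents that add atoms: none
Why: Buffered fluoride desilylation frees the C6 hydroxyl without acyl migration or loss of the allylic tiglate.

Step 18
Reactants: 22 4-hydroxybenzoic acid
Product: 24 4-{[tert-butyl(dimethyl)silyl]oxy}benzoic acid, via bis-silylated benzoate 23 (not isolated)
Conditions: t-BuMe2SiCl (2.3 equiv), imidazole, DMF, 23 °C; then AcOH/THF/H2O, 23 °C
Reagents that add atoms: tert-butyl(chloro)dimethylsilane, CC(C)(C)[Si](C)(C)Cl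
Why: Exhaustive silylation followed by selective hydrolysis of the far more labile silyl ester leaves the phenol masked as an aryl silyl ether that is inert to acylation conditions.

Step 19
Reactants: 21 (3R,3aS,4S,8S,8aR)-3,4-dihydroxy-6,8a-dimethyl-3-(propan-2-yl)-1,2,3,3a,4,5,8,8a-octahydroazulen-8-yl (2E)-2-methylbut-2-enoate; 24 4-{[tert-butyl(dimethyl)silyl]oxy}benzoic acid
Product: 25 (3R,3aS,4S,8S,8aR)-3-hydroxy-6,8a-dimethyl-8-{[(2E)-2-methylbut-2-enoyl]oxy}-3-(propan-2-yl)-1,2,3,3a,4,5,8,8a-octahydroazulen-4-yl 4-{[tert-butyl(dimethyl)silyl]oxy}benzoate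
Conditions: EDC·HCl, DMAP, CH2Cl2, 23 °C
Reagents that add atoms: none
Why: Steglich esterification acylates the secondary C6 hydroxyl; the tertiary C4 hydroxyl does not react.

Step 20
Reactants: 25 (3R,3aS,4S,8S,8aR)-3-hydroxy-6,8a-dimethyl-8-{[(2E)-2-methylbut-2-enoyl]oxy}-3-(propan-2-yl)-1,2,3,3a,4,5,8,8a-octahydroazulen-4-yl 4-{[tert-butyl(dimethyl)silyl]oxy}benzoate
Product: 26 (3R,3aS,4S,8S,8aR)-3-hydroxy-6,8a-dimethyl-8-{[(2E)-2-methylbut-2-enoyl]oxy}-3-(propan-2-yl)-1,2,3,3a,4,5,8,8a-octahydroazulen-4-yl 4-hydroxybenzoate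
Conditions: Bu4NF (1.1 equiv), AcOH (1.2 equiv), THF, 0 °C
Reagents that add atoms: none
Why: Acetic-acid-buffered fluoride cleaves the aryl silyl ether within minutes and leaves both esters and the tertiary alcohol intact, giving the target.

**Compound list**

1 | methyl 3-oxocyclopent-1-ene-1-carboxylate | COC(=O)C1=CC(=O)CC1 | starting material
2 | methyl (3R)-3-hydroxycyclopent-1-ene-1-carboxylate | COC(=O)C1=C[C@H](O)CC1 | intermediate
3 | methyl (3R)-3-{[tert-butyl(dimethyl)silyl]oxy}cyclopent-1-ene-1-carboxylate | COC(=O)C1=C[C@H](O[Si](C)(C)C(C)(C)C)CC1 | intermediate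
4 | tert-butyl({(1R,2R)-2-ethenyl-3-[methoxy(trimethylsilyloxy)methylidene]cyclopentyl}oxy)dimethylsilane (silyl ketene acetal, not isolated) | COC(O[Si](C)(C)C)=C1CC[C@@H](O[Si](C)(C)C(C)(C)C)[C@@H]1C=C | intermediate
5 | methyl (1S,2R,3R)-3-{[tert-butyl(dimethyl)silyl]oxy}-2-ethenylcyclopentane-1-carboxylate | COC(=O)[C@H]1CC[C@@H](O[Si](C)(C)C(C)(C)C)[C@@H]1C=C | intermediate
6 | methyl (1S,2R,3R)-2-ethenyl-3-hydroxycyclopentane-1-carboxylate | COC(=O)[C@H]1CC[C@@H](O)[C@@H]1C=C | intermediate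
7 | methyl (1S,2R)-2-ethenyl-3-oxocyclopentane-1-carboxylate | COC(=O)[C@H]1CCC(=O)[C@@H]1C=C | intermediate
8 | methyl (1S,2R,3R)-2-ethenyl-3-hydroxy-3-(propan-2-yl)cyclopentane-1-carboxylate | COC(=O)[C@H]1CC[C@@](O)(C(C)C)[C@@H]1C=C | intermediate
9 | methyl (1S,2R,3R)-3-hydroxy-3-(propan-2-yl)-2-(1,2,4-trioxolan-3-yl)cyclopentane-1-carboxylate (ozonide, both epimers at the trioxolane carbon, not isolated) | COC(=O)[C@H]1CC[C@@](O)(C(C)C)[C@@H]1C1OCOO1 | intermediate
10 | methyl (1S,2R,3R)-2-formyl-3-hydroxy-3-(propan-2-yl)cyclopentane-1-carboxylate | COC(=O)[C@H]1CC[C@@](O)(C(C)C)[C@@H]1C=O | intermediate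
11 | methyl (1S,2S,3R)-3-hydroxy-2-[(1S)-1-hydroxy-3-methylbut-3-en-1-yl]-3-(propan-2-yl)cyclopentane-1-carboxylate | COC(=O)[C@H]1CC[C@@](O)(C(C)C)[C@@H]1[C@@H](O)CC(C)=C | intermediate
12 | methyl (1S,2S,3R)-2-[(1S)-1-{[tert-butyl(dimethyl)silyl]oxy}-3-methylbut-3-en-1-yl]-3-hydroxy-3-(propan-2-yl)cyclopentane-1-carboxylate | COC(=O)[C@H]1CC[C@@](O)(C(C)C)[C@@H]1[C@@H](O[Si](C)(C)C(C)(C)C)CC(C)=C | intermediate
13 | methyl (1R,2S,3R)-2-[(1S)-1-{[tert-butyl(dimethyl)silyl]oxy}-3-methylbut-3-en-1-yl]-3-hydroxy-1-methyl-3-(propan-2-yl)cyclopentane-1-carboxylate (not isolated) | COC(=O)[C@]1(C)CC[C@@](O)(C(C)C)[C@@H]1[C@@H](O[Si](C)(C)C(C)(C)C)CC(C)=C | intermediate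
14 | (1R,4R,7S)-7-[(1S)-1-{[tert-butyl(dimethyl)silyl]oxy}-3-methylbut-3-en-1-yl]-4-methyl-1-(propan-2-yl)-2-oxabicyclo[2.2.1]heptan-3-one | O=C1O[C@@]2(C(C)C)CC[C@]1(C)[C@H]2[C@@H](O[Si](C)(C)C(C)(C)C)CC(C)=C | intermediate
15 | 1-[(1R,2S,3R)-2-[(1S)-1-{[tert-butyl(dimethyl)silyl]oxy}-3-methylbut-3-en-1-yl]-3-hydroxy-1-methyl-3-(propan-2-yl)cyclopentyl]-3-(trimethylsilyl)prop-2-yn-1-one | C[Si](C)(C)C#CC(=O)[C@]1(C)CC[C@@](O)(C(C)C)[C@@H]1[C@@H](O[Si](C)(C)C(C)(C)C)CC(C)=C | intermediate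
16 | (1R,2S,3R)-2-[(1S)-1-{[tert-butyl(dimethyl)silyl]oxy}-3-methylbut-3-en-1-yl]-3-[(1R)-1-hydroxy-3-(trimethylsilyl)prop-2-yn-1-yl]-3-methyl-1-(propan-2-yl)cyclopentan-1-ol | C[Si](C)(C)C#C[C@H](O)[C@]1(C)CC[C@@](O)(C(C)C)[C@@H]1[C@@H](O[Si](C)(C)C(C)(C)C)CC(C)=C | intermediate
17 | (1R,2S,3R)-2-[(1S)-1-{[tert-butyl(dimethyl)silyl]oxy}-3-methylbut-3-en-1-yl]-3-[(1S)-1-hydroxyprop-2-yn-1-yl]-3-methyl-1-(propan-2-yl)cyclopentan-1-ol | C#C[C@H](O)[C@]1(C)CC[C@@](O)(C(C)C)[C@@H]1[C@@H](O[Si](C)(C)C(C)(C)C)CC(C)=C | intermediate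
18 | (1R,2S,3R)-2-[(1S)-1-{[tert-butyl(dimethyl)silyl]oxy}-3-methylbut-3-en-1-yl]-3-[(1S)-1-hydroxyprop-2-en-1-yl]-3-methyl-1-(propan-2-yl)cyclopentan-1-ol | C=C[C@H](O)[C@]1(C)CC[C@@](O)(C(C)C)[C@@H]1[C@@H](O[Si](C)(C)C(C)(C)C)CC(C)=C | intermediate
19 | (3R,3aS,4S,8S,8aR)-4-{[tert-butyl(dimethyl)silyl]oxy}-6,8a-dimethyl-3-(propan-2-yl)-1,2,3,3a,4,5,8,8a-octahydroazulene-3,8-diol | O[C@H]1C=C(C)C[C@H](O[Si](C)(C)C(C)(C)C)[C@@H]2[C@@]1(C)CC[C@@]2(O)C(C)C | intermediate
20 | (3R,3aS,4S,8S,8aR)-4-{[tert-butyl(dimethyl)silyl]oxy}-3-hydroxy-6,8a-dimethyl-3-(propan-2-yl)-1,2,3,3a,4,5,8,8a-octahydroazulen-8-yl (2E)-2-methylbut-2-enoate | C/C=C(\C)C(=O)O[C@H]1C=C(C)C[C@H](O[Si](C)(C)C(C)(C)C)[C@@H]2[C@@]1(C)CC[C@@]2(O)C(C)C | intermediate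
21 | (3R,3aS,4S,8S,8aR)-3,4-dihydroxy-6,8a-dimethyl-3-(propan-2-yl)-1,2,3,3a,4,5,8,8a-octahydroazulen-8-yl (2E)-2-methylbut-2-enoate | C/C=C(\C)C(=O)O[C@H]1C=C(C)C[C@H](O)[C@@H]2[C@@]1(C)CC[C@@]2(O)C(C)C | intermediate
22 | 4-hydroxybenzoic acid | OC(=O)c1ccc(O)cc1 | starting material
23 | tert-butyldimethylsilyl 4-{[tert-butyl(dimethyl)silyl]oxy}benzoate (not isolated) | CC(C)(C)[Si](C)(C)OC(=O)c1ccc(O[Si](C)(C)C(C)(C)C)cc1 | intermediate
24 | 4-{[tert-butyl(dimethyl)silyl]oxy}benzoic acid | CC(C)(C)[Si](C)(C)Oc1ccc(C(=O)O)cc1 | intermediate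
25 | (3R,3aS,4S,8S,8aR)-3-hydroxy-6,8a-dimethyl-8-{[(2E)-2-methylbut-2-enoyl]oxy}-3-(propan-2-yl)-1,2,3,3a,4,5,8,8a-octahydroazulen-4-yl 4-{[tert-butyl(dimethyl)silyl]oxy}benzoate | C/C=C(\C)C(=O)O[C@H]1C=C(C)C[C@H](OC(=O)c2ccc(O[Si](C)(C)C(C)(C)C)cc2)[C@@H]2[C@@]1(C)CC[C@@]2(O)C(C)C | intermediate
26 | (3R,3aS,4S,8S,8aR)-3-hydroxy-6,8a-dimethyl-8-{[(2E)-2-methylbut-2-enoyl]oxy}-3-(propan-2-yl)-1,2,3,3a,4,5,8,8a-octahydroazulen-4-yl 4-hydroxybenzoate | C/C=C(\C)C(=O)O[C@H]1C=C(C)C[C@H](OC(=O)c2ccc(O)cc2)[C@@H]2[C@@]1(C)CC[C@@]2(O)C(C)C | target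

**Step count and risks**

Total step count: 20. Longest linear sequence: 19 steps (steps 1–17, 19 and 20; step 18 prepares the side-chain acid).

The three steps most likely to fail:

Step 8 (C6 configuration from chelate control). If the indium Barbier reaction gives a poor C6 ratio, substrate control is replaced by catalyst control. The fallback sets out from aldehyde 10. Me3SiOTf and 2,6-lutidine cap the tertiary hydroxyl to give methyl (1S,2R,3R)-2-formyl-3-(propan-2-yl)-3-[(trimethylsilyl)oxy]cyclopentane-1-carboxylate F1. A Keck asymmetric methallylation (methallyltributylstannane, (S)-BINOL and Ti(OiPr)4, 10 mol % each) then sets C6 and gives methyl (1S,2S,3R)-2-[(1S)-1-hydroxy-3-methylbut-3-en-1-yl]-3-(propan-2-yl)-3-[(trimethylsilyl)oxy]cyclopentane-1-carboxylate F2. t-BuMe2SiOTf and 2,6-lutidine give the bis-silyl ether methyl (1S,2S,3R)-2-[(1S)-1-{[tert-butyl(dimethyl)silyl]oxy}-3-methylbut-3-en-1-yl]-3-(propan-2-yl)-3-[(trimethylsilyl)oxy]cyclopentane-1-carboxylate F3. K2CO3 in MeOH removes only the tertiary trimethylsilyl ether, and the route is rejoined at 12.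

Step 10 (face selectivity of the C1 methylation and closure of the bridged lactone). If steric approach control is insufficient, the configuration is enforced by ring strain. The fallback sets out from diol 11. NaOMe in MeOH epimerises C1 and closes the cis-fused γ-lactone with the C6 hydroxyl, (3S,3aS,4R,6aR)-4-hydroxy-3-(2-methylprop-2-en-1-yl)-4-(propan-2-yl)hexahydro-1H-cyclopenta[c]furan-1-one F4. LiN(i-Pr)2 (2.2 equiv) and MeI alkylate the ring-fusion enolate, which can only give the cis-fused (3S,3aS,4R,6aR)-4-hydroxy-6a-methyl-3-(2-methylprop-2-en-1-yl)-4-(propan-2-yl)hexahydro-1H-cyclopenta[c]furan-1-one F5. LiC≡CSiMe3 opens this lactone to 1-[(1R,2S,3R)-3-hydroxy-2-[(1S)-1-hydroxy-3-methylbut-3-en-1-yl]-1-methyl-3-(propan-2-yl)cyclopentyl]-3-(trimethylsilyl)prop-2-yn-1-one F6. Selective silylation of its secondary hydroxyl (t-BuMe2SiOTf, 2,6-lutidine, −78 °C) rejoins the route at ynone 15.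

Step 11 (single addition to a very hindered bridged lactone). If the alkynyllithium does not add, or adds twice, the acyl group is activated differently. The fallback sets out from lactone 14, which is opened with Me2AlN(OMe)Me (from MeNHOMe·HCl and Me3Al, CH2Cl2, 0 → 40 °C) to the Weinreb amide (1R,2S,3R)-2-[(1S)-1-{[tert-butyl(dimethyl)silyl]oxy}-3-methylbut-3-en-1-yl]-3-hydroxy-N-methoxy-N,1-dimethyl-3-(propan-2-yl)cyclopentane-1-carboxamide F7. Its chelated tetrahedral intermediate stops cleanly at the ketone on treatment with LiC≡CSiMe3 (2.2 equiv, THF, −78 → 0 °C), and the route is rejoined at ynone 15.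

Further compounds
F1 | step 8 | methyl (1S,2R,3R)-2-formyl-3-(propan-2-yl)-3-[(trimethylsilyl)oxy]cyclopentane-1-carboxylate | COC(=O)[C@H]1CC[C@@](O[Si](C)(C)C)(C(C)C)[C@@H]1C=O
F2 | step 8 | methyl (1S,2S,3R)-2-[(1S)-1-hydroxy-3-methylbut-3-en-1-yl]-3-(propan-2-yl)-3-[(trimethylsilyl)oxy]cyclopentane-1-carboxylate | COC(=O)[C@H]1CC[C@@](O[Si](C)(C)C)(C(C)C)[C@@H]1[C@@H](O)CC(C)=C
F3 | step 8 | methyl (1S,2S,3R)-2-[(1S)-1-{[tert-butyl(dimethyl)silyl]oxy}-3-methylbut-3-en-1-yl]-3-(propan-2-yl)-3-[(trimethylsilyl)oxy]cyclopentane-1-carboxylate | COC(=O)[C@H]1CC[C@@](O[Si](C)(C)C)(C(C)C)[C@@H]1[C@@H](O[Si](C)(C)C(C)(C)C)CC(C)=C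
F4 | step 10 | (3S,3aS,4R,6aR)-4-hydroxy-3-(2-methylprop-2-en-1-yl)-4-(propan-2-yl)hexahydro-1H-cyclopenta[c]furan-1-one | O=C1O[C@@H](CC(C)=C)[C@@H]2[C@H]1CC[C@@]2(O)C(C)C
F5 | step 10 | (3S,3aS,4R,6aR)-4-hydroxy-6a-methyl-3-(2-methylprop-2-en-1-yl)-4-(propan-2-yl)hexahydro-1H-cyclopenta[c]furan-1-one | O=C1O[C@@H](CC(C)=C)[C@@H]2[C@@]1(C)CC[C@@]2(O)C(C)C
F6 | step 10 | 1-[(1R,2S,3R)-3-hydroxy-2-[(1S)-1-hydroxy-3-methylbut-3-en-1-yl]-1-methyl-3-(propan-2-yl)cyclopentyl]-3-(trimethylsilyl)prop-2-yn-1-one | C[Si](C)(C)C#CC(=O)[C@]1(C)CC[C@@](O)(C(C)C)[C@@H]1[C@@H](O)CC(C)=C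
F7 | step 11 | (1R,2S,3R)-2-[(1S)-1-{[tert-butyl(dimethyl)silyl]oxy}-3-methylbut-3-en-1-yl]-3-hydroxy-N-methoxy-N,1-dimethyl-3-(propan-2-yl)cyclopentane-1-carboxamide | CON(C)C(=O)[C@]1(C)CC[C@@](O)(C(C)C)[C@@H]1[C@@H](O[Si](C)(C)C(C)(C)C)CC(C)=C
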